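(All runs stem from a simulated flask for an exercise.)

- Put the rate constant of X on a logarithmic scale and work in powers of ten: the three new flasks share their charges and their time and differ in temperature, and you need X at the end of each.

| flask | G | E | temperature | remark | time |
|---|---|---|---|---|---|
| eta | 18 mM (fed, over 1.5 min) | 4 equiv | 25 °C | run made earlier |  |
| theta | 72 mM (fed, over 1.5 min) | 4 equiv | 55 °C | run made earlier |  |
| beta | 36 mM (fed, over 1.5 min) | 2 equiv | 25 °C | run made earlier |  |
| Wednesday's | 36 mM (fed, over 1.5 min) | 4.00 equiv | 55 °C |  | 2.0 h |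
| Sunday's | 36 mM (fed, over 1.5 min) | 4.00 equiv | 30 °C |  | 2.0 h |
| Tuesday's | 36 mM (fed, over 1.5 min) | 4.00 equiv | 80 °C |  | 2.0 h |

- eta (time / h: X / %): 0.417: 1.0; 0.667: 1.3; 0.833: 1.1; 1.33: 2.6; 2.00: 4.8; 4.00: 7.9; 6.00: 10.9
- theta (time / min: X / %): 4.00: 6.2; 12.0: 19.5; 20.0: 27.4; 30.0: 31.7; 40.0: 32.6; 60.0: 33.9; 80.0: 32.8
- beta (time / h: X / %): 1.00: 3.6; 2.00: 3.6; 3.00: 5.1; 4.00: 7.8; 6.00: 10.0

(each reading ± 0.5 percentage points)

- what was read earlier has a scatter of 0.5 percentage points, one standard deviation

1. the best flask by amount of X, in percent of the G charged; "all alike" if 1.5 percentage points covers them all (Wednesday's / Sunday's / Tuesday's / all alike)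
2. amount of X at the end, in percent of the G charged, Wednesday's
3. amount of X at the end, in percent of the G charged, Sunday's
4. amount of X at the end, in percent of the G charged, Tuesday's

- Start cold: eta and beta both hold E at 72.0 mM on different charges of G, and at 6.00 h their percentages differ by 0.9 percentage points against a scatter of 0.5 points per reading, so you may write the rate of X as k[G][E], and eta's slope gives k = 0.00421 L mol⁻¹ min⁻¹.

- Theta, at 55 °C with E at 288 mM, has 19.5% at 12.0 min, and counting from the middle of the feed gives k = 0.0602 L mol⁻¹ min⁻¹, so on these readings k gains a factor of ten over a rise of 26.0 K; call this rise the decade step D.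

- The objection is that no run varies E alone, so the first power of E is my assumption and D carries it; I cannot compute that doubt away.

- Sunday's flask lies 0.193 of a decade above eta, which gives the pseudo-first-order constant r = k[E] = 0.0566 h⁻¹ and, on a straight line, 11.3%.

- But G falls as it reacts; the exponential gives 10.6%, which is 0.70 points lower, against a scatter of 0.5 points per reading, so I commit to the exponential figure for Sunday's.

- Wednesday's has r = 0.520 h⁻¹, but I doubt that a slope holds, since theta's readings stand flat near 33.9%; r would reach that height in 0.796 h, less than the time allowed, so I take that height as my estimate for Wednesday's, and for Tuesday's too, where D puts the same climb at 5.20 min, though D says nothing of heights and theta held twice the concentration of E.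

- The forecast names Wednesday's with 22% (11% to 34%), 11% (7% to 15%) for Sunday's and 15% (5% to 30%) for Tuesday's, reasoning that “a competing loss of G or E wins when hot”; for Wednesday's my height stands higher than its figure.

- The flasks give 33.5% for Wednesday's, 11.9% for Sunday's and 29.2% for Tuesday's, so Wednesday's leads as forecast, and Sunday's lies within the forecast's range, while Wednesday's and Tuesday's stand higher than its figures. In Sunday's flask the half-life of G by the forward step alone, at 0.915 h, is 10 h, longer than the 2.0 h of the run, and G stands at 88.1% of its charge at 2.00 h, whereas in Wednesday's flask X moves from 31.8% at 1.00 h to 33.5% at 2.00 h.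

    G + E ⇌ X + Z (K = 0.140, k = 0.550 L mol⁻¹ min⁻¹, Ea = 75.0 kJ mol⁻¹, ΔH = 28.0 kJ mol⁻¹)
    2 E → L (k = 0.120 L mol⁻¹ min⁻¹, Ea = 77.0 kJ mol⁻¹)
    (constants at 80 °C)

- Carry D to the same Sunday's flask read at 30 min: 26.0 K gives the same r and so 2.72%, and the computed flask holds 3.32%.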